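## Retrosynthetic overview

1. The C13 acetate is installed last, by singlet-oxygen ene reaction on the C7=C11 butenolide alkene followed by allylic transposition.
2. The ten-membered carbocycle is closed at C5–C6 by an intramolecular vinylogous aldol addition, then E1cB elimination to the ylidene butenolide. The 1,4-oxa bridge forms by itself as the C4–OH/C1-ketone hemiketal.
3. The C1–C2 ketone bond joins the two chiral-pool halves in a photochemical nickel/hydrogen-atom-transfer acyl–alkyl coupling of a lactol with a primary iodide.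
4. The lactol half comes from (S)-5-oxotetrahydrofuran-2-carboxylic acid (C8 bought; butenolide built on its carboxyl; C10 set by trans-methylation). The iodide comes from (R)-linalool (C4 bought) by ozonolysis and photochemical alkoxy-radical fragmentation. The side chain comes from (R)-3-bromo-2-hydroxy-2-methylpropanoic acid.
5. Ring order: butenolide, then ten-membered carbocycle, with the tetrahydrofuran hemiketal bridge closing spontaneously.

Assumption: ring–chain tautomers are drawn in one form (8 as the lactol, 12 and 16–18 as open hydroxy ketones, 19–24 as the 1,4-hemiketal), and germacrane numbering (C1–C15) is used in names and comments.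

## Route

Step 1
Reactants: 1 (S)-5-oxotetrahydrofuran-2-carboxylic acid
Product: 3 (5S)-5-(2-diazoacetyl)dihydrofuran-2(3H)-one, via acid chloride 2 (not isolated)
Conditions: (COCl)2, cat. DMF, CH2Cl2, 0 °C to rt; then CH2N2 (3 equiv), Et2O, 0 °C
Reagents that add atoms: diazomethane C=[N+]=[N-]
Why: Acid chloride formation and Arndt–Eistert-type acylation of diazomethane run without amine base, so the bought C8 centre (S) is kept.

Step 2
Reactants: 3 (5S)-5-(2-diazoacetyl)dihydrofuran-2(3H)-one; 4 2-(diethoxyphosphoryl)propanoic acid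
Product: 6 3-methyl-4-[(2S)-5-oxotetrahydrofuran-2-yl]furan-2(5H)-one, via phosphonate keto ester 5 (not isolated)
Conditions: Rh2(OAc)4 (1 mol %), CH2Cl2, rt; then LiCl, i-Pr2NEt, MeCN, rt
Reagents that add atoms: none
Why: Carbenoid O–H insertion gives the α-acyloxy ketone, and an intramolecular Horner–Wadsworth–Emmons reaction under Masamune–Roush conditions closes the butenolide without touching C8.

Step 3
Reactants: 6 3-methyl-4-[(2S)-5-oxotetrahydrofuran-2-yl]furan-2(5H)-one
Product: 7 3-methyl-4-[(2S,4R)-4-methyl-5-oxotetrahydrofuran-2-yl]furan-2(5H)-one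
Conditions: LiN(i-Pr)2 (2.2 equiv), THF, −78 °C; MeI (1.0 equiv), −78 °C; NH4Cl
Reagents that add atoms: iodomethane CI
Why: Dianion alkylation: the lithium 2-furanolate masks the butenolide, and the more basic lactone enolate is methylated anti to the ring substituent at C8, so the bought centre sets C10 (R, trans).

Step 4
Reactants: 7 3-methyl-4-[(2S,4R)-4-methyl-5-oxotetrahydrofuran-2-yl]furan-2(5H)-one
Product: 8 4-[(2S,4R)-5-hydroxy-4-methyltetrahydrofuran-2-yl]-3-methylfuran-2(5H)-one (anomer mixture)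
Conditions: LiN(SiMe3)2 (1.05 equiv), THF, −78 °C; i-Bu2AlH (1.2 equiv), −78 °C; Rochelle salt
Reagents that add atoms: none
Why: In situ enolate protection of the butenolide as its furanolate lets the aluminium hydride reduce only the saturated lactone to the lactol (partial reduction); the anomeric centre is of no consequence.

Step 5
Reactants: 9 (R)-linalool
Product: 10 (5R)-5-methyl-5-vinyltetrahydrofuran-2-ol (anomer mixture)
Conditions: O3, CH2Cl2–MeOH, −78 °C; Me2S
Reagents that add atoms: ozone [O-][O+]=O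
Why: Ozonolysis is selective for the electron-rich trisubstituted alkene over the vinyl group, and the hydroxy aldehyde closes to the lactol; C4 (R) is bought.

Step 6
Reactants: 10 (5R)-5-methyl-5-vinyltetrahydrofuran-2-ol
Product: 11 (3R)-5-iodo-3-methylpent-1-en-3-yl formate
Conditions: PhI(OAc)2, I2, CH2Cl2, visible light, rt
Reagents that add atoms: iodine II
Why: Suárez alkoxy-radical fragmentation: photolysis of the anomeric hypoiodite, β-scission to the primary C2 radical and iodine trapping leave the tertiary alcohol as its formate, with C4 untouched.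

Step 7
Reactants: 8 4-[(2S,4R)-5-hydroxy-4-methyltetrahydrofuran-2-yl]-3-methylfuran-2(5H)-one; 11 (3R)-5-iodo-3-methylpent-1-en-3-yl formate
Product: 12 (3R,7R,9S)-9-hydroxy-3,7-dimethyl-9-(4-methyl-5-oxo-2,5-dihydrofuran-3-yl)-6-oxonon-1-en-3-yl formate (in equilibrium with its cyclic hemiketal)
Conditions: NiBr2(dme) (10 mol %), 4,4'-di-tert-butyl-2,2'-bipyridine, Ir[dF(CF3)ppy]2(dtbbpy)PF6 (1 mol %), quinuclidine (20 mol %), K2CO3, 1,4-dioxane, 450 nm LEDs, rt
Reagents that add atoms: none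
Why: Proposed new method: a lactol serves as a latent γ-hydroxy aldehyde in nickel/photoredox/hydrogen-atom-transfer acyl–alkyl coupling — the quinuclidinium radical cation made by the photoexcited iridium complex abstracts the formyl hydrogen of the open tautomer, the acyl radical is captured by the alkylnickel species from oxidative addition of 11, and reductive elimination from trivalent nickel forms the C1–C2 ketone bond without touching C4, C8 or C10; the closest known reaction type is the aldehyde C–H alkylation with alkyl bromides under the same triple catalysis.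

Step 8
Reactants: 13 (2R)-3-bromo-2-hydroxy-2-methylpropanoic acid
Product: 15 (2R)-3-chloro-2-hydroxy-2-methylpropanoic acid, via sodium glycidate 14 (not isolated)
Conditions: NaOH (2.1 equiv), H2O, 0 °C to rt; then conc. HCl, 0 °C to rt
Reagents that add atoms: hydrogen chloride Cl
Why: Intramolecular Williamson closure to the glycidate and acid-mediated epoxide opening by chloride at the unhindered CH2 exchange Br for Cl without touching the bought quaternary centre.

Step 9
Reactants: 12 (3R,7R,9S)-9-hydroxy-3,7-dimethyl-9-(4-methyl-5-oxo-2,5-dihydrofuran-3-yl)-6-oxonon-1-en-3-yl formate; 15 (2R)-3-chloro-2-hydroxy-2-methylpropanoic acid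
Product: 16 (1S,3R,7R)-7-(formyloxy)-3,7-dimethyl-1-(4-methyl-5-oxo-2,5-dihydrofuran-3-yl)-4-oxonon-8-en-1-yl (2R)-3-chloro-2-hydroxy-2-methylpropanoate
Conditions: DCC, DMAP (cat.), CH2Cl2, 0 °C to rt
Reagents that add atoms: none
Why: Steglich esterification of the only secondary hydroxyl (C8) goes with retention at C8 and C2'; the tertiary hydroxyls stay free and the C4 formate prevents spiroketal formation.

Step 10
Reactants: 16 (1S,3R,7R)-7-(formyloxy)-3,7-dimethyl-1-(4-methyl-5-oxo-2,5-dihydrofuran-3-yl)-4-oxonon-8-en-1-yl (2R)-3-chloro-2-hydroxy-2-methylpropanoate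
Product: 18 (1S,3R,7R)-7-hydroxy-3,7-dimethyl-1-(4-methyl-5-oxo-2,5-dihydrofuran-3-yl)-4,8-dioxooctan-1-yl (2R)-3-chloro-2-hydroxy-2-methylpropanoate, via formate aldehyde 17 (not isolated)
Conditions: O3, CH2Cl2–MeOH, −78 °C; Me2S; then KHCO3 (cat.), MeOH, 0 °C to rt
Reagents that add atoms: ozone [O-][O+]=O
Why: Chemoselective ozonolysis of the terminal vinyl group (the tetrasubstituted enoate alkene is electron-poor) and base-catalysed methanolysis of the labile formate free the C5 aldehyde and the C4 hydroxyl.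

Step 11
Reactants: 18 (1S,3R,7R)-7-hydroxy-3,7-dimethyl-1-(4-methyl-5-oxo-2,5-dihydrofuran-3-yl)-4,8-dioxooctan-1-yl (2R)-3-chloro-2-hydroxy-2-methylpropanoate
Product: 19 (1S,4R,8S,10R)-1,4-epoxy-1,5-dihydroxygermacr-7(11)-en-12,6-olid-8-yl (2R)-3-chloro-2-hydroxy-2-methylpropanoate (C5/C6 epimers)
Conditions: LiN(SiMe3)2 (3.1 equiv), THF (2 mM), −78 °C; AcOH
Reagents that add atoms: none
Why: Intramolecular vinylogous aldol addition of the lithium 2-furanolate (γ-attack, α-position blocked) onto the non-enolisable aldehyde closes the ten-membered ring; the cis-bridged C1 hemiketal (1S) is set thermodynamically by C4, and the new C5/C6 centres are erased in step 12.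

Step 12
Reactants: 19 (1S,4R,8S,10R)-1,4-epoxy-1,5-dihydroxygermacr-7(11)-en-12,6-olid-8-yl (2R)-3-chloro-2-hydroxy-2-methylpropanoate
Product: 21 (1S,4R,5E,8S,10R)-1,4-epoxy-1-hydroxygermacra-5,7(11)-dien-12,6-olid-8-yl (2R)-3-chloro-2-hydroxy-2-methylpropanoate, via mesylate 20 (not isolated)
Conditions: MsCl, Et3N, CH2Cl2, −20 °C; then DBU, 0 °C
Reagents that add atoms: none
Why: Selective mesylation of the only secondary hydroxyl and E1cB elimination through the butenolide dienolate give the ylidene butenolide, the ring enforcing the C4/C7-cis (5E) geometry.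

Step 13
Reactants: 21 (1S,4R,5E,8S,10R)-1,4-epoxy-1-hydroxygermacra-5,7(11)-dien-12,6-olid-8-yl (2R)-3-chloro-2-hydroxy-2-methylpropanoate
Product: 24 (1S,4R,5E,8S,10R)-13-acetoxy-1,4-epoxy-1-hydroxygermacra-5,7(11)-dien-12,6-olid-8-yl (2R)-3-chloro-2-hydroxy-2-methylpropanoate (CNP0414417.3), via hydroperoxide 22 (not isolated), via tertiary alcohol 23 (not isolated)
Conditions: O2, tetraphenylporphyrin (cat.), CH2Cl2, visible light, 0 °C; PPh3; then AcOH, NaOAc, 40 °C
Reagents that add atoms: dioxygen O=O; acetic acid CC(=O)O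
Why: Schenck ene reaction of singlet oxygen with the α,β-unsaturated lactone (gem regioselectivity: hydrogen from the C13 methyl, oxygen to C7), phosphine reduction and SN1' acetolysis of the bis-allylic tertiary alcohol (allylic transposition) return the conjugated diene with the C13 acetate; C7 ends sp2.

## Compound list

1 | (S)-5-oxotetrahydrofuran-2-carboxylic acid | O=C1CC[C@@H](C(=O)O)O1 | starting material
2 | (S)-5-oxotetrahydrofuran-2-carbonyl chloride | O=C1CC[C@@H](C(=O)Cl)O1 | intermediate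
3 | (5S)-5-(2-diazoacetyl)dihydrofuran-2(3H)-one | O=C1CC[C@@H](C(=O)C=[N+]=[N-])O1 | intermediate
4 | 2-(diethoxyphosphoryl)propanoic acid | CCOP(=O)(OCC)C(C)C(=O)O | starting material
5 | 2-oxo-2-[(2S)-5-oxotetrahydrofuran-2-yl]ethyl 2-(diethoxyphosphoryl)propanoate | CCOP(=O)(OCC)C(C)C(=O)OCC(=O)[C@@H]1CCC(=O)O1 | intermediate
6 | 3-methyl-4-[(2S)-5-oxotetrahydrofuran-2-yl]furan-2(5H)-one | O=C1CC[C@@H](C2=C(C)C(=O)OC2)O1 | intermediate
7 | 3-methyl-4-[(2S,4R)-4-methyl-5-oxotetrahydrofuran-2-yl]furan-2(5H)-one | O=C1[C@H](C)C[C@@H](C2=C(C)C(=O)OC2)O1 | intermediate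
8 | 4-[(2S,4R)-5-hydroxy-4-methyltetrahydrofuran-2-yl]-3-methylfuran-2(5H)-one | OC1[C@H](C)C[C@@H](C2=C(C)C(=O)OC2)O1 | intermediate
9 | (R)-linalool | C=C[C@@](O)(C)CCC=C(C)C | starting material
10 | (5R)-5-methyl-5-vinyltetrahydrofuran-2-ol | C=C[C@@]1(C)CCC(O)O1 | intermediate
11 | (3R)-5-iodo-3-methylpent-1-en-3-yl formate | C=C[C@@](OC=O)(C)CCI | intermediate
12 | (3R,7R,9S)-9-hydroxy-3,7-dimethyl-9-(4-methyl-5-oxo-2,5-dihydrofuran-3-yl)-6-oxonon-1-en-3-yl formate | C=C[C@@](OC=O)(C)CCC(=O)[C@H](C)C[C@@H](C1=C(C)C(=O)OC1)O | intermediate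
13 | (2R)-3-bromo-2-hydroxy-2-methylpropanoic acid | OC(=O)[C@@](C)(O)CBr | starting material
14 | sodium (2S)-2-methyloxirane-2-carboxylate | [Na+].[O-]C(=O)[C@]1(C)CO1 | intermediate
15 | (2R)-3-chloro-2-hydroxy-2-methylpropanoic acid | OC(=O)[C@@](C)(O)CCl | intermediate
16 | (1S,3R,7R)-7-(formyloxy)-3,7-dimethyl-1-(4-methyl-5-oxo-2,5-dihydrofuran-3-yl)-4-oxonon-8-en-1-yl (2R)-3-chloro-2-hydroxy-2-methylpropanoate | C=C[C@@](OC=O)(C)CCC(=O)[C@H](C)C[C@@H](C1=C(C)C(=O)OC1)OC(=O)[C@@](C)(O)CCl | intermediate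
17 | (1S,3R,7R)-7-(formyloxy)-3,7-dimethyl-1-(4-methyl-5-oxo-2,5-dihydrofuran-3-yl)-4,8-dioxooctan-1-yl (2R)-3-chloro-2-hydroxy-2-methylpropanoate | O=C[C@@](OC=O)(C)CCC(=O)[C@H](C)C[C@@H](C1=C(C)C(=O)OC1)OC(=O)[C@@](C)(O)CCl | intermediate
18 | (1S,3R,7R)-7-hydroxy-3,7-dimethyl-1-(4-methyl-5-oxo-2,5-dihydrofuran-3-yl)-4,8-dioxooctan-1-yl (2R)-3-chloro-2-hydroxy-2-methylpropanoate | O=C[C@@](O)(C)CCC(=O)[C@H](C)C[C@@H](C1=C(C)C(=O)OC1)OC(=O)[C@@](C)(O)CCl | intermediate
19 | (1S,4R,8S,10R)-1,4-epoxy-1,5-dihydroxygermacr-7(11)-en-12,6-olid-8-yl (2R)-3-chloro-2-hydroxy-2-methylpropanoate | CC1=C2C(C(O)[C@@]3(C)CC[C@](O)(O3)[C@H](C)C[C@@H]2OC(=O)[C@@](C)(O)CCl)OC1=O | intermediate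
20 | 5-O-mesylate of 19 | CC1=C2C(C(OS(C)(=O)=O)[C@@]3(C)CC[C@](O)(O3)[C@H](C)C[C@@H]2OC(=O)[C@@](C)(O)CCl)OC1=O | intermediate
21 | (1S,4R,5E,8S,10R)-1,4-epoxy-1-hydroxygermacra-5,7(11)-dien-12,6-olid-8-yl (2R)-3-chloro-2-hydroxy-2-methylpropanoate | CC1=C2/C(=C\[C@@]3(C)CC[C@](O)(O3)[C@H](C)C[C@@H]2OC(=O)[C@@](C)(O)CCl)OC1=O | intermediate
22 | (1S,4R,5E,8S,10R)-1,4-epoxy-7-hydroperoxy-1-hydroxygermacra-5,11(13)-dien-12,6-olid-8-yl (2R)-3-chloro-2-hydroxy-2-methylpropanoate | C=C1C(=O)O\C(=C\[C@@]3(C)CC[C@](O)(O3)[C@H](C)C[C@@H]2OC(=O)[C@@](C)(O)CCl)C12OO | intermediate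
23 | (1S,4R,5E,8S,10R)-1,4-epoxy-1,7-dihydroxygermacra-5,11(13)-dien-12,6-olid-8-yl (2R)-3-chloro-2-hydroxy-2-methylpropanoate | C=C1C(=O)O\C(=C\[C@@]3(C)CC[C@](O)(O3)[C@H](C)C[C@@H]2OC(=O)[C@@](C)(O)CCl)C12O | intermediate
24 | (1S,4R,5E,8S,10R)-13-acetoxy-1,4-epoxy-1-hydroxygermacra-5,7(11)-dien-12,6-olid-8-yl (2R)-3-chloro-2-hydroxy-2-methylpropanoate (CNP0414417.3) | CC(=O)OCC1=C2/C(=C\[C@@]3(C)CC[C@](O)(O3)[C@H](C)C[C@@H]2OC(=O)[C@@](C)(O)CCl)OC1=O | target

## Step count and risks

Total steps: 13. Longest linear sequence: 10 (steps 1–4, 7, 9–13).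

Three steps most likely to fail:

**Step 7 (the proposed new coupling).** The cyclic lactol dominates over the open aldehyde, and hydrogen abstraction at the anomeric C–H would lead back to lactone 7 or to fragmentation instead of the acyl radical. The fallback uses known polar chemistry, sets out from 7 and 11 and comes back at 18. Formate 11 is cleaved with K2CO3 in MeOH to (3R)-5-iodo-3-methylpent-1-en-3-ol F1. F1 is deprotonated with MeLi, lithiated with t-BuLi at −78 °C and transmetallated with CeCl3. The organocerium is added to lactone 7, whose butenolide has first been masked as the furanolate with LiN(SiMe3)2, giving 4-[(1S,3R,7R)-1,7-dihydroxy-3,7-dimethyl-4-oxonon-8-en-1-yl]-3-methylfuran-2(5H)-one F2. F2 is esterified at once with 15 (DCC, DMAP), before it can spiroketalise, to (1S,3R,7R)-7-hydroxy-3,7-dimethyl-1-(4-methyl-5-oxo-2,5-dihydrofuran-3-yl)-4-oxonon-8-en-1-yl (2R)-3-chloro-2-hydroxy-2-methylpropanoate F3. Ozonolysis of F3 (O3, then Me2S) gives 18.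

**Step 11 (ten-membered ring closure).** A medium ring is formed from a trianion, in competition with oligomerisation and with reactions of the chlorohydrin alkoxide. The fallback replaces aldol/elimination by an intramolecular Wittig olefination, sets out from 16 and comes back at 21. Wohl–Ziegler bromination of 16 (NBS, AIBN) at the butenolide γ-carbon gives the C6 bromide of 16 F4. PPh3 converts F4 into the C6 triphenylphosphonium bromide of 16 F5. Ozonolysis and formate methanolysis as in step 10 give the C6 triphenylphosphonium bromide of 18 F6. Et3N at high dilution forms the stabilised ylide, which closes directly to 21.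

**Step 13 (C13 oxygenation).** The diene is electron-poor, so the ene reaction may be slow, and singlet oxygen could instead attack the C5=C6 enol-lactone bond. The fallback sets out from 21 and comes back at 24. Radical bromination of 21 (NBS, AIBN) at the C13 methyl gives the 13-bromide of 21 F7, and AgOAc in AcOH displaces bromide to give 24.

## Further compounds

F1 | step 7 | (3R)-5-iodo-3-methylpent-1-en-3-ol | C=C[C@@](O)(C)CCI
F2 | step 7 | 4-[(1S,3R,7R)-1,7-dihydroxy-3,7-dimethyl-4-oxonon-8-en-1-yl]-3-methylfuran-2(5H)-one | C=C[C@@](O)(C)CCC(=O)[C@H](C)C[C@@H](C1=C(C)C(=O)OC1)O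
F3 | step 7 | (1S,3R,7R)-7-hydroxy-3,7-dimethyl-1-(4-methyl-5-oxo-2,5-dihydrofuran-3-yl)-4-oxonon-8-en-1-yl (2R)-3-chloro-2-hydroxy-2-methylpropanoate | C=C[C@@](O)(C)CCC(=O)[C@H](C)C[C@@H](C1=C(C)C(=O)OC1)OC(=O)[C@@](C)(O)CCl
F4 | step 11 | C6 bromide of 16 | C=C[C@@](OC=O)(C)CCC(=O)[C@H](C)C[C@@H](C1=C(C)C(=O)OC1Br)OC(=O)[C@@](C)(O)CCl
F5 | step 11 | C6 triphenylphosphonium bromide of 16 | C=C[C@@](OC=O)(C)CCC(=O)[C@H](C)C[C@@H](C1=C(C)C(=O)OC1[P+](c2ccccc2)(c3ccccc3)c4ccccc4)OC(=O)[C@@](C)(O)CCl.[Br-]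
F6 | step 11 | C6 triphenylphosphonium bromide of 18 | O=C[C@@](O)(C)CCC(=O)[C@H](C)C[C@@H](C1=C(C)C(=O)OC1[P+](c2ccccc2)(c3ccccc3)c4ccccc4)OC(=O)[C@@](C)(O)CCl.[Br-]
F7 | step 13 | 13-bromide of 21 | BrCC1=C2/C(=C\[C@@]3(C)CC[C@](O)(O3)[C@H](C)C[C@@H]2OC(=O)[C@@](C)(O)CCl)OC1=O
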